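**Retrosynthetic overview**
1. Core numbering: five-membered ring C1(H)–C2–C3–C4(Me, ArCH)–C5; seven-membered ring C5=C6–C7(CMe2OH)–C8–C9–C10(Me)–C1; C1' is the aryl-bearing CH. Endgame: ArOMe → ArOH, both CHO groups by ortho-lithiation/DMF, the C7 carbinol by Mukaiyama hydration of an isopropenyl group, removal of a temporary C9 ketone.
2. Key disconnection: C5–C6 and C7–C8. Cyclopentanone 18 (C5=O, with a but-3-yn-2-yl chain on C1 supplying C10, C9, C8) plus a (Z)-3-methylbuta-1,3-dienyllithium (C6, C7, isopropenyl): 1,2-addition, 5-exo-dig hydroalkoxylation and Claisen rearrangement in one pot.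
3. Enabling feature: the C5=C6 alkene, exocyclic to the five-membered ring, lies γ,δ to C9 within the seven-membered ring (C9–C8–C7–C6=C5). With a temporary C9 ketone this is a Claisen retron, and sp2 C5 is the former ketone carbon of the cyclopentanone.
4. C10 and C1: enolate alkylation of ketone 13 with (S)-lactate triflate. C4 and C1': Ireland–Claisen rearrangement of a cyclopentenyl arylacetate, with chirality from one CBS reduction.
5. Ring order: five-membered ring bought (cyclotene) → transient oxolane → seven-membered ring by [3,3] ring expansion; the arene is bought and functionalised last.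

Key step: step 14

Remark: CIP descriptors in the names change along the route where substituent priorities change; no stereocentre is inverted once set, and the SMILES strings are authoritative. Compounds 1, 4, 11, 14 and 19 are taken as purchasable.

**Step 1**
Reactants: 1 2-hydroxy-3-methylcyclopent-2-en-1-one (cyclotene)
Product: 2 2-methoxy-3-methylcyclopent-2-en-1-one
Conditions: MeI, K2CO3, acetone, 56 °C
Reagents that add atoms: iodomethane, CI
Why: Williamson O-methylation of the acidic enol of the α-diketone should give the methyl enol ether that later masks the C5 ketone.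

**Step 2**
Reactants: 2 2-methoxy-3-methylcyclopent-2-en-1-one
Product: 3 (1R)-2-methoxy-3-methylcyclopent-2-en-1-ol
Conditions: (S)-2-methyl-CBS-oxazaborolidine (15 mol %), BH3·SMe2, THF, −30 °C
Reagents that add atoms: none
Why: Corey–Bakshi–Shibata reduction, in which the catalyst distinguishes the alkoxy-alkene flank from the CH2 flank of the enone and should deliver hydride to give the (R)-carbinol, the only stereocentre of the route set by catalysis.

**Step 3**
Reactants: 3 (1R)-2-methoxy-3-methylcyclopent-2-en-1-ol; 4 (2,4,6-trimethoxyphenyl)acetic acid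
Product: 5 (1R)-2-methoxy-3-methylcyclopent-2-en-1-yl (2,4,6-trimethoxyphenyl)acetate
Conditions: DCC, DMAP (cat.), CH2Cl2, 0 → 23 °C
Reagents that add atoms: none
Why: Steglich esterification under neutral conditions should spare the acid-labile enol ether and leave the carbinol centre untouched.

**Step 4**
Reactants: 5 (1R)-2-methoxy-3-methylcyclopent-2-en-1-yl (2,4,6-trimethoxyphenyl)acetate
Product: 8 (2S)-2-[(1R)-1-methyl-2-oxocyclopentyl]-2-(2,4,6-trimethoxyphenyl)acetic acid, via silyl ketene acetal 6 (not isolated), via silyl ester 7 (not isolated)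
Conditions: KN(SiMe3)2, Me3SiCl, THF, −78 → 60 °C; then 1 M HCl, THF, 23 °C
Reagents that add atoms: water, O
Why: Ireland–Claisen rearrangement in which the (Z)-silyl ketene acetal reacts suprafacially on the face of the C–O bond, so the carbinol configuration is transferred to quaternary C4, while a chair transition state (the boat would eclipse the ketene acetal with the ring methoxy group and the aryl group with the C4 methyl) should set C1'; acid then cleaves the silyl ester and unmasks the C5 ketone.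

**Step 5**
Reactants: 8 (2S)-2-[(1R)-1-methyl-2-oxocyclopentyl]-2-(2,4,6-trimethoxyphenyl)acetic acid
Product: 9 (2R)-2-[(1R)-2-hydroxy-1-methylcyclopentyl]-2-(2,4,6-trimethoxyphenyl)ethan-1-ol (both epimers at the ring carbinol)
Conditions: LiAlH4, THF, 0 → 66 °C
Reagents that add atoms: none
Why: Hydride reduction of acid and ketone should give the diol; the new ring carbinol centre is transient (re-oxidised in step 6) and no set centre is touched.

**Step 6**
Reactants: 9 (2R)-2-[(1R)-2-hydroxy-1-methylcyclopentyl]-2-(2,4,6-trimethoxyphenyl)ethan-1-ol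
Product: 10 (2S)-2-[(1R)-1-methyl-2-oxocyclopentyl]-2-(2,4,6-trimethoxyphenyl)acetaldehyde
Conditions: (COCl)2, DMSO, CH2Cl2, −78 °C; Et3N, −78 → 0 °C
Reagents that add atoms: none
Why: Swern oxidation activates both hydroxyl groups before base is added, so the keto aldehyde should form without lactol or lactone formation, and the α-aryl centre is shielded from enolisation by the twisted di-ortho-substituted aryl group and the adjacent quaternary carbon.

**Step 7**
Reactants: 10 (2S)-2-[(1R)-1-methyl-2-oxocyclopentyl]-2-(2,4,6-trimethoxyphenyl)acetaldehyde; 11 isopropyltriphenylphosphonium iodide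
Product: 12 (2R)-2-methyl-2-[(1S)-3-methyl-1-(2,4,6-trimethoxyphenyl)but-2-en-1-yl]cyclopentan-1-one
Conditions: 11, n-BuLi, THF, 0 °C; then 10, −78 → 23 °C
Reagents that add atoms: none
Why: Wittig olefination with the unstabilised isopropylidene ylide should take the aldehyde in preference to the neopentyl-type ketone.

**Step 8**
Reactants: 12 (2R)-2-methyl-2-[(1S)-3-methyl-1-(2,4,6-trimethoxyphenyl)but-2-en-1-yl]cyclopentan-1-one
Product: 13 (2R)-2-methyl-2-[(1S)-3-methyl-1-(2,4,6-trimethoxyphenyl)butyl]cyclopentan-1-one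
Conditions: H2 (1 atm), 10% Pd/C, EtOAc, 23 °C
Reagents that add atoms: none
Why: Catalytic hydrogenation of the only alkene should complete the isobutyl group without touching a stereocentre.

**Step 9**
Reactants: 13 (2R)-2-methyl-2-[(1S)-3-methyl-1-(2,4,6-trimethoxyphenyl)butyl]cyclopentan-1-one; 14 ethyl (2S)-2-{[(trifluoromethyl)sulfonyl]oxy}propanoate
Product: 15 ethyl (2S)-2-[(1R,3R)-3-methyl-3-[(1S)-3-methyl-1-(2,4,6-trimethoxyphenyl)butyl]-2-oxocyclopentyl]propanoate
Conditions: LiN(i-Pr)2, THF, −78 °C; then 14, −78 → −30 °C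
Reagents that add atoms: none
Why: Enolate SN2 alkylation in which the only possible enolate attacks the α-triflyloxy ester with inversion, fixing C10 from (S)-lactate, and the electrophile should enter trans to the bulky aryl-bearing group on C4, the arrangement also expected to be favoured at equilibrium.

**Step 10**
Reactants: 15 ethyl (2S)-2-[(1R,3R)-3-methyl-3-[(1S)-3-methyl-1-(2,4,6-trimethoxyphenyl)butyl]-2-oxocyclopentyl]propanoate
Product: 16 (2S)-2-[(1R,3R)-2-hydroxy-3-methyl-3-[(1R)-3-methyl-1-(2,4,6-trimethoxyphenyl)butyl]cyclopentyl]propan-1-ol (both epimers at the ring carbinol)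
Conditions: LiAlH4, THF, 0 °C
Reagents that add atoms: none
Why: Hydride reduction of ester and ketone should give the diol without base-mediated epimerisation of C10 or C1.

**Step 11**
Reactants: 16 (2S)-2-[(1R,3R)-2-hydroxy-3-methyl-3-[(1R)-3-methyl-1-(2,4,6-trimethoxyphenyl)butyl]cyclopentyl]propan-1-ol
Product: 17 (2S)-2-[(1R,3R)-3-methyl-3-[(1S)-3-methyl-1-(2,4,6-trimethoxyphenyl)butyl]-2-oxocyclopentyl]propanal
Conditions: (COCl)2, DMSO, CH2Cl2, −78 °C; Et3N, −78 → −20 °C
Reagents that add atoms: none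
Why: Swern oxidation of both alcohols at low temperature should return the ketone and give the aldehyde with C10 intact.

**Step 12**
Reactants: 17 (2S)-2-[(1R,3R)-3-methyl-3-[(1S)-3-methyl-1-(2,4,6-trimethoxyphenyl)butyl]-2-oxocyclopentyl]propanal
Product: 18 (2R,5R)-5-[(2S)-but-3-yn-2-yl]-2-methyl-2-[(1S)-3-methyl-1-(2,4,6-trimethoxyphenyl)butyl]cyclopentan-1-one
Conditions: dimethyl (1-diazo-2-oxopropyl)phosphonate, K2CO3, MeOH, 0 → 23 °C
Reagents that add atoms: dimethyl (1-diazo-2-oxopropyl)phosphonate, CC(=O)C(=[N+]=[N-])P(=O)(OC)OC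
Why: Seyferth–Gilbert homologation (Ohira–Bestmann reagent) should convert the aldehyde, not the hindered ketone, into the terminal alkyne, and the mild carbonate medium can at most funnel C1 towards the favoured trans arrangement.

**Step 13**
Reactants: 19 2-methylbut-1-en-3-yne
Product: 20 tributyl[(1Z)-3-methylbuta-1,3-dien-1-yl]stannane
Conditions: Bu3SnH, ZrCl4 (20 mol %), toluene, 0 °C
Reagents that add atoms: tributylstannane, CCCC[SnH](CCCC)CCCC
Why: Lewis acid-catalysed anti-hydrostannation of the terminal alkyne should give the (Z)-alkenylstannane, a halide-free source of the (Z)-dienyllithium.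

**Step 14**
Reactants: 18 (2R,5R)-5-[(2S)-but-3-yn-2-yl]-2-methyl-2-[(1S)-3-methyl-1-(2,4,6-trimethoxyphenyl)butyl]cyclopentan-1-one; 20 tributyl[(1Z)-3-methylbuta-1,3-dien-1-yl]stannane
Product: 24 (3R,5R,8S,8aR)-3,8-dimethyl-3-[(1R)-3-methyl-1-(2,4,6-trimethoxyphenyl)butyl]-5-(prop-1-en-2-yl)-2,3,5,6,8,8a-hexahydroazulen-7(1H)-one, via dienyllithium 21 (not isolated), via tertiary alcohol 22 (not isolated), via methyleneoxolane 23 (not isolated)
Conditions: 20 (2.3 equiv), n-BuLi (2.2 equiv), THF, −78 °C; 18, −78 → −30 °C; AcOH (2.3 equiv); THF → PhMe/MeCN; AuCl (5 mol %), 23 °C; then 170 °C (sealed tube)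
Reagents that add atoms: none
Why: Tin–lithium exchange gives the (Z)-dienyllithium 21; one equivalent deprotonates the alkyne and the next adds to the C5 ketone (C5–C6 bond) to give 22 after the acetic acid quench, AuCl then promotes 5-exo-dig addition of the C5 hydroxyl to the alkyne to give the 2-methyleneoxolane 23, and heating effects a Claisen rearrangement in which C8 bonds to C7 as the C5–O bond breaks, leaving the C5=C6 alkene and a C9 ketone. The closest known reaction type is the tandem 5-exo-dig cyclisation/Claisen rearrangement of 1-alkenyl-4-pentyn-1-ols to cyclohept-4-enones, here telescoped with the organolithium addition and run with a neutral gold catalyst instead of base. Ring closures: the oxolane by 5-exo-dig attack of oxygen on C9, and the seven-membered ring by a [3,3]-sigmatropic two-carbon ring expansion of that oxolane through the only possible transition state. C7 is set by suprafacial chirality transfer from the C5 carbinol, the Z-alkene geometry placing the isopropenyl group cis to H-1; C5 is only a relay centre and ends sp2. The step needs addition on the ketone face that puts oxygen cis to the butynyl chain, which should follow from attack anti to that chain and anti to the pseudo-axial C4 methyl group, and exo regiochemistry in the cyclisation, which the five-atom tether secures. It also needs retention of C10 next to the new ketone, which the base-free conditions with lithium acetate as the only buffer should secure.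

**Step 15**
Reactants: 24 (3R,5R,8S,8aR)-3,8-dimethyl-3-[(1R)-3-methyl-1-(2,4,6-trimethoxyphenyl)butyl]-5-(prop-1-en-2-yl)-2,3,5,6,8,8a-hexahydroazulen-7(1H)-one
Product: 25 (3R,5R,8S,8aR)-3,8-dimethyl-3-[(1R)-3-methyl-1-(2,4,6-trimethoxyphenyl)butyl]-5-(prop-1-en-2-yl)-1,2,3,5,6,7,8,8a-octahydroazulen-7-ol (both C7 epimers)
Conditions: NaBH4, CeCl3·7H2O, MeOH, −40 °C
Reagents that add atoms: none
Why: Luche reduction should remove the C9 carbonyl quickly and without base strong enough to epimerise C10; the configuration of the new carbinol is irrelevant.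

**Step 16**
Reactants: 25 (3R,5R,8S,8aR)-3,8-dimethyl-3-[(1R)-3-methyl-1-(2,4,6-trimethoxyphenyl)butyl]-5-(prop-1-en-2-yl)-1,2,3,5,6,7,8,8a-octahydroazulen-7-ol
Product: 26 O-[(3R,5R,8S,8aR)-3,8-dimethyl-3-[(1R)-3-methyl-1-(2,4,6-trimethoxyphenyl)butyl]-5-(prop-1-en-2-yl)-1,2,3,5,6,7,8,8a-octahydroazulen-7-yl] S-methyl carbonodithioate
Conditions: NaH, imidazole (cat.), CS2, THF, 0 → 23 °C; then MeI
Reagents that add atoms: carbon disulfide, S=C=S; iodomethane, CI
Why: Standard xanthate formation from the secondary alkoxide, with no epimerisable centre left in the molecule.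

**Step 17**
Reactants: 26 O-[(3R,5R,8S,8aR)-3,8-dimethyl-3-[(1R)-3-methyl-1-(2,4,6-trimethoxyphenyl)butyl]-5-(prop-1-en-2-yl)-1,2,3,5,6,7,8,8a-octahydroazulen-7-yl] S-methyl carbonodithioate
Product: 27 (3R,5R,8R,8aR)-3,8-dimethyl-3-[(1R)-3-methyl-1-(2,4,6-trimethoxyphenyl)butyl]-5-(prop-1-en-2-yl)-1,2,3,5,6,7,8,8a-octahydroazulene
Conditions: Bu3SnH, AIBN (cat.), toluene, 100 °C
Reagents that add atoms: none
Why: Barton–McCombie deoxygenation; the secondary C9 radical has only 4-exo or 5-endo cyclisation paths to either alkene, so reduction by the stannane should win.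

**Step 18**
Reactants: 27 (3R,5R,8R,8aR)-3,8-dimethyl-3-[(1R)-3-methyl-1-(2,4,6-trimethoxyphenyl)butyl]-5-(prop-1-en-2-yl)-1,2,3,5,6,7,8,8a-octahydroazulene
Product: 28 2-[(3R,5R,8R,8aR)-3,8-dimethyl-3-[(1R)-3-methyl-1-(2,4,6-trimethoxyphenyl)butyl]-1,2,3,5,6,7,8,8a-octahydroazulen-5-yl]propan-2-ol
Conditions: Co(acac)2 (20 mol %), PhSiH3, O2 (1 atm), THF, 23 °C; then aq. Na2S2O3
Reagents that add atoms: dioxygen, O=O
Why: Mukaiyama hydration should be Markovnikov-selective and take the 1,1-disubstituted isopropenyl alkene in preference to the hindered trisubstituted C5=C6 alkene; no stereocentre is created.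

**Step 19**
Reactants: 28 2-[(3R,5R,8R,8aR)-3,8-dimethyl-3-[(1R)-3-methyl-1-(2,4,6-trimethoxyphenyl)butyl]-1,2,3,5,6,7,8,8a-octahydroazulen-5-yl]propan-2-ol
Product: 30 5-[(1R)-1-[(3R,5R,8R,8aR)-5-(2-hydroxypropan-2-yl)-3,8-dimethyl-1,2,3,5,6,7,8,8a-octahydroazulen-3-yl]-3-methylbutyl]-2,4,6-trimethoxybenzene-1,3-dicarbaldehyde, via monoformyl aminoalkoxide 29 (not isolated)
Conditions: n-BuLi (2.1 equiv), TMEDA, THF, 0 °C; DMF (1.2 equiv), −78 → 0 °C; n-BuLi (1.5 equiv), 0 °C; DMF (excess); aq. NH4Cl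
Reagents that add atoms: N,N-dimethylformamide, CN(C)C=O
Why: Directed ortho-metalation at the ring positions flanked by two methoxy groups, with the tertiary alcohol carried as its alkoxide and the first formyl group held as its lithium α-amino alkoxide during the second lithiation, should install both aldehydes without acid.

**Step 20**
Reactants: 30 5-[(1R)-1-[(3R,5R,8R,8aR)-5-(2-hydroxypropan-2-yl)-3,8-dimethyl-1,2,3,5,6,7,8,8a-octahydroazulen-3-yl]-3-methylbutyl]-2,4,6-trimethoxybenzene-1,3-dicarbaldehyde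
Product: 31 5-[(1R)-1-[(3R,5R,8R,8aR)-5-(2-hydroxypropan-2-yl)-3,8-dimethyl-1,2,3,5,6,7,8,8a-octahydroazulen-3-yl]-3-methylbutyl]-2,4,6-trihydroxybenzene-1,3-dicarbaldehyde (CNP0281883.1)
Conditions: NaSEt (excess), DMF, 130 °C; then cold 1 M HCl to pH 4
Reagents that add atoms: none
Why: Thiolate SN2 demethylation of aryl methyl ethers activated by ortho and para formyl groups works under basic conditions, which avoid acid-induced addition of a free phenol to the C5=C6 alkene.

**Compound list**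
1 | 2-hydroxy-3-methylcyclopent-2-en-1-one (cyclotene) | CC1=C(O)C(=O)CC1 | starting material
2 | 2-methoxy-3-methylcyclopent-2-en-1-one | CC1=C(OC)C(=O)CC1 | intermediate
3 | (1R)-2-methoxy-3-methylcyclopent-2-en-1-ol | O[C@H]1C(OC)=C(C)CC1 | intermediate
4 | (2,4,6-trimethoxyphenyl)acetic acid | COc1cc(OC)c(CC(=O)O)c(OC)c1 | starting material
5 | (1R)-2-methoxy-3-methylcyclopent-2-en-1-yl (2,4,6-trimethoxyphenyl)acetate | COc1cc(OC)c(CC(=O)O[C@H]2C(OC)=C(C)CC2)c(OC)c1 | intermediate
6 | (Z)-trimethylsilyl ketene acetal of 5 (aryl cis to OSiMe3) | COc1cc(OC)c(/C=C(\O[Si](C)(C)C)O[C@H]2C(OC)=C(C)CC2)c(OC)c1 | intermediate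
7 | trimethylsilyl (2R)-2-[(1R)-2-methoxy-1-methylcyclopent-2-en-1-yl]-2-(2,4,6-trimethoxyphenyl)acetate | C[Si](C)(C)OC(=O)[C@@H](c1c(OC)cc(OC)cc1OC)[C@@]1(C)CCC=C1OC | intermediate
8 | (2S)-2-[(1R)-1-methyl-2-oxocyclopentyl]-2-(2,4,6-trimethoxyphenyl)acetic acid | OC(=O)[C@@H](c1c(OC)cc(OC)cc1OC)[C@@]1(C)CCCC1=O | intermediate
9 | (2R)-2-[(1R)-2-hydroxy-1-methylcyclopentyl]-2-(2,4,6-trimethoxyphenyl)ethan-1-ol, both epimers at the ring carbinol | OC[C@@H](c1c(OC)cc(OC)cc1OC)[C@@]1(C)CCCC1O | intermediate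
10 | (2S)-2-[(1R)-1-methyl-2-oxocyclopentyl]-2-(2,4,6-trimethoxyphenyl)acetaldehyde | O=C[C@@H](c1c(OC)cc(OC)cc1OC)[C@@]1(C)CCCC1=O | intermediate
11 | isopropyltriphenylphosphonium iodide | CC(C)[P+](c1ccccc1)(c1ccccc1)c1ccccc1.[I-] | starting material
12 | (2R)-2-methyl-2-[(1S)-3-methyl-1-(2,4,6-trimethoxyphenyl)but-2-en-1-yl]cyclopentan-1-one | CC(C)=C[C@@H](c1c(OC)cc(OC)cc1OC)[C@@]1(C)CCCC1=O | intermediate
13 | (2R)-2-methyl-2-[(1S)-3-methyl-1-(2,4,6-trimethoxyphenyl)butyl]cyclopentan-1-one | CC(C)C[C@@H](c1c(OC)cc(OC)cc1OC)[C@@]1(C)CCCC1=O | intermediate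
14 | ethyl (2S)-2-{[(trifluoromethyl)sulfonyl]oxy}propanoate | CCOC(=O)[C@H](C)OS(=O)(=O)C(F)(F)F | starting material
15 | ethyl (2S)-2-[(1R,3R)-3-methyl-3-[(1S)-3-methyl-1-(2,4,6-trimethoxyphenyl)butyl]-2-oxocyclopentyl]propanoate | CC(C)C[C@@H](c1c(OC)cc(OC)cc1OC)[C@@]1(C)CC[C@@H](C1=O)[C@H](C)C(=O)OCC | intermediate
16 | (2S)-2-[(1R,3R)-2-hydroxy-3-methyl-3-[(1R)-3-methyl-1-(2,4,6-trimethoxyphenyl)butyl]cyclopentyl]propan-1-ol, both epimers at the ring carbinol | CC(C)C[C@@H](c1c(OC)cc(OC)cc1OC)[C@@]1(C)CC[C@@H](C1O)[C@H](C)CO | intermediate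
17 | (2S)-2-[(1R,3R)-3-methyl-3-[(1S)-3-methyl-1-(2,4,6-trimethoxyphenyl)butyl]-2-oxocyclopentyl]propanal | CC(C)C[C@@H](c1c(OC)cc(OC)cc1OC)[C@@]1(C)CC[C@@H](C1=O)[C@H](C)C=O | intermediate
18 | (2R,5R)-5-[(2S)-but-3-yn-2-yl]-2-methyl-2-[(1S)-3-methyl-1-(2,4,6-trimethoxyphenyl)butyl]cyclopentan-1-one | CC(C)C[C@@H](c1c(OC)cc(OC)cc1OC)[C@@]1(C)CC[C@@H](C1=O)[C@H](C)C#C | intermediate
19 | 2-methylbut-1-en-3-yne | CC(=C)C#C | starting material
20 | tributyl[(1Z)-3-methylbuta-1,3-dien-1-yl]stannane | CC(=C)/C=C\[Sn](CCCC)(CCCC)CCCC | intermediate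
21 | [(1Z)-3-methylbuta-1,3-dien-1-yl]lithium | [Li]/C=C\C(C)=C | intermediate
22 | (1S,2R,5R)-5-[(2S)-but-3-yn-2-yl]-2-methyl-1-[(1Z)-3-methylbuta-1,3-dien-1-yl]-2-[(1R)-3-methyl-1-(2,4,6-trimethoxyphenyl)butyl]cyclopentan-1-ol | CC(C)C[C@@H](c1c(OC)cc(OC)cc1OC)[C@@]1(C)CC[C@@H]([C@@]1(O)/C=C\C(C)=C)[C@H](C)C#C | intermediate
23 | (3S,3aR,6R,6aS)-3,6-dimethyl-2-methylidene-6a-[(1Z)-3-methylbuta-1,3-dien-1-yl]-6-[(1R)-3-methyl-1-(2,4,6-trimethoxyphenyl)butyl]hexahydro-2H-cyclopenta[b]furan | CC(C)C[C@@H](c1c(OC)cc(OC)cc1OC)[C@@]1(C)CC[C@@H]2[C@H](C)C(=C)O[C@]12/C=C\C(C)=C | intermediate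
24 | (3R,5R,8S,8aR)-3,8-dimethyl-3-[(1R)-3-methyl-1-(2,4,6-trimethoxyphenyl)butyl]-5-(prop-1-en-2-yl)-2,3,5,6,8,8a-hexahydroazulen-7(1H)-one | CC(C)C[C@@H](c1c(OC)cc(OC)cc1OC)[C@@]1(C)CC[C@H]2C1=C[C@H](C(C)=C)CC(=O)[C@H]2C | intermediate
25 | (3R,5R,8S,8aR)-3,8-dimethyl-3-[(1R)-3-methyl-1-(2,4,6-trimethoxyphenyl)butyl]-5-(prop-1-en-2-yl)-1,2,3,5,6,7,8,8a-octahydroazulen-7-ol, both C7 epimers | CC(C)C[C@@H](c1c(OC)cc(OC)cc1OC)[C@@]1(C)CC[C@H]2C1=C[C@H](C(C)=C)CC(O)[C@H]2C | intermediate
26 | O-[(3R,5R,8S,8aR)-3,8-dimethyl-3-[(1R)-3-methyl-1-(2,4,6-trimethoxyphenyl)butyl]-5-(prop-1-en-2-yl)-1,2,3,5,6,7,8,8a-octahydroazulen-7-yl] S-methyl carbonodithioate | CC(C)C[C@@H](c1c(OC)cc(OC)cc1OC)[C@@]1(C)CC[C@H]2C1=C[C@H](C(C)=C)CC(OC(=S)SC)[C@H]2C | intermediate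
27 | (3R,5R,8R,8aR)-3,8-dimethyl-3-[(1R)-3-methyl-1-(2,4,6-trimethoxyphenyl)butyl]-5-(prop-1-en-2-yl)-1,2,3,5,6,7,8,8a-octahydroazulene | CC(C)C[C@@H](c1c(OC)cc(OC)cc1OC)[C@@]1(C)CC[C@H]2C1=C[C@H](C(C)=C)CC[C@H]2C | intermediate
28 | 2-[(3R,5R,8R,8aR)-3,8-dimethyl-3-[(1R)-3-methyl-1-(2,4,6-trimethoxyphenyl)butyl]-1,2,3,5,6,7,8,8a-octahydroazulen-5-yl]propan-2-ol | CC(C)C[C@@H](c1c(OC)cc(OC)cc1OC)[C@@]1(C)CC[C@H]2C1=C[C@H](C(C)(C)O)CC[C@H]2C | intermediate
29 | dilithium salt of the monoformylated arene held as its α-(dimethylamino)benzyl alkoxide, tertiary alkoxide at C7 side chain | CC(C)C[C@@H](c1c(OC)c(C([O-])N(C)C)c(OC)cc1OC)[C@@]1(C)CC[C@H]2C1=C[C@H](C(C)(C)[O-])CC[C@H]2C.[Li+].[Li+] | intermediate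
30 | 5-[(1R)-1-[(3R,5R,8R,8aR)-5-(2-hydroxypropan-2-yl)-3,8-dimethyl-1,2,3,5,6,7,8,8a-octahydroazulen-3-yl]-3-methylbutyl]-2,4,6-trimethoxybenzene-1,3-dicarbaldehyde | CC(C)C[C@@H](c1c(OC)c(C=O)c(OC)c(C=O)c1OC)[C@@]1(C)CC[C@H]2C1=C[C@H](C(C)(C)O)CC[C@H]2C | intermediate
31 | 5-[(1R)-1-[(3R,5R,8R,8aR)-5-(2-hydroxypropan-2-yl)-3,8-dimethyl-1,2,3,5,6,7,8,8a-octahydroazulen-3-yl]-3-methylbutyl]-2,4,6-trihydroxybenzene-1,3-dicarbaldehyde | CC(C)C[C@@H](c1c(O)c(C=O)c(O)c(C=O)c1O)[C@@]1(C)CC[C@H]2C1=C[C@H](C(C)(C)O)CC[C@H]2C | target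

**Step count**
Total: 20 steps. Longest linear sequence: 19 steps (steps 1–12 and 14–20); step 13 is a one-step side branch.

**Steps most likely to fail**

Step 14. The alkenyllithium may act only as a base towards the terminal alkyne and the C1–H of 18 instead of adding, or the addition may occur on the other ketone face so that the oxygen cannot reach the alkyne. The gold-catalysed cyclisation may also be slowed by the lithium salts, letting the exocyclic enol ether drift into the ring before the slow rearrangement of a (Z)-alkenyl ether. The fallback sets out from 15 and returns at 24. Keto ester 15, which has no acidic alkyne, is treated with dienyllithium 21 at −78 °C; on warming the tertiary alkoxide should close onto the ester to give the cis-fused lactone (3S,3aR,6R,6aS)-3,6-dimethyl-6a-[(1Z)-3-methylbuta-1,3-dien-1-yl]-6-[(1R)-3-methyl-1-(2,4,6-trimethoxyphenyl)butyl]hexahydro-2H-cyclopenta[b]furan-2-one F1. Carbonyl methylenation of F1 with Cp2TiMe2 (toluene, 70 °C, dark) should give enol ether 23, with C8 now coming from the titanium reagent, and the Claisen rearrangement (thermal, or promoted by i-Bu3Al at low temperature) should then give 24. This fallback removes the alkyne and gold problems but not the dependence on the facial selectivity of the addition.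

Step 4. Partition between chair and boat transition states, or incomplete (Z)-selectivity in the enolisation, would erode the configuration at C1'; C4 is safe because it is fixed by suprafacial transfer. The fallback sets out from 8, whatever its composition at C1', and returns at 9. NaBH4 reduction of the C5 ketone from the face opposite the side chain, then lactonisation on acidification, should give the cis-fused lactone (3aR,6aR)-3a-methyl-3-(2,4,6-trimethoxyphenyl)hexahydro-2H-cyclopenta[b]furan-2-one F2 as a mixture at the aryl-bearing carbon. Deprotonation with LiN(i-Pr)2 and kinetic protonation of the planar enolate from the convex face (2,6-di-tert-butylphenol, −78 °C) should give (3R,3aR,6aR)-3a-methyl-3-(2,4,6-trimethoxyphenyl)hexahydro-2H-cyclopenta[b]furan-2-one F3, with the aryl group on the concave face, which is the required C1' configuration. LiAlH4 then opens F3 to diol 9 as a single ring-carbinol epimer, and the route continues with step 6.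

Step 9. The triflate may be lost by E2 elimination to ethyl acrylate, the enolate may be O-alkylated, or the electrophile may approach C1 with poor facial selectivity. The fallback sets out from 13 and returns at 18. Aldol addition of the lithium enolate of 13 to acetaldehyde gives (2R)-5-(1-hydroxyethyl)-2-methyl-2-[(1S)-3-methyl-1-(2,4,6-trimethoxyphenyl)butyl]cyclopentan-1-one F4. Mesylation and elimination (MsCl, Et3N; DBU) gives (2R,5E)-5-ethylidene-2-methyl-2-[(1S)-3-methyl-1-(2,4,6-trimethoxyphenyl)butyl]cyclopentan-1-one F5. BINOL-catalysed conjugate alkynylation of this fixed s-cis enone with a (trimethylsilyl)ethynylboronate sets C10 under catalyst control, the antipode of the 3,3'-disubstituted BINOL being chosen to give the (S)-propargylic centre, and gives (2R)-2-methyl-2-[(1S)-3-methyl-1-(2,4,6-trimethoxyphenyl)butyl]-5-[(2S)-4-(trimethylsilyl)but-3-yn-2-yl]cyclopentan-1-one F6. K2CO3 in MeOH then removes the silyl group and equilibrates C1 to the trans arrangement, giving 18.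

**Further compounds**
F1 | step 14 | (3S,3aR,6R,6aS)-3,6-dimethyl-6a-[(1Z)-3-methylbuta-1,3-dien-1-yl]-6-[(1R)-3-methyl-1-(2,4,6-trimethoxyphenyl)butyl]hexahydro-2H-cyclopenta[b]furan-2-one | CC(C)C[C@@H](c1c(OC)cc(OC)cc1OC)[C@@]1(C)CC[C@@H]2[C@H](C)C(=O)O[C@]12/C=C\C(C)=C
F2 | step 4 | (3aR,6aR)-3a-methyl-3-(2,4,6-trimethoxyphenyl)hexahydro-2H-cyclopenta[b]furan-2-one, both C3 epimers | O=C1O[C@@H]2CCC[C@]2(C)C1c1c(OC)cc(OC)cc1OC
F3 | step 4 | (3R,3aR,6aR)-3a-methyl-3-(2,4,6-trimethoxyphenyl)hexahydro-2H-cyclopenta[b]furan-2-one | O=C1O[C@@H]2CCC[C@]2(C)[C@@H]1c1c(OC)cc(OC)cc1OC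
F4 | step 9 | (2R)-5-(1-hydroxyethyl)-2-methyl-2-[(1S)-3-methyl-1-(2,4,6-trimethoxyphenyl)butyl]cyclopentan-1-one, mixture at C5 and the carbinol | CC(C)C[C@@H](c1c(OC)cc(OC)cc1OC)[C@@]1(C)CCC(C(C)O)C1=O
F5 | step 9 | (2R,5E)-5-ethylidene-2-methyl-2-[(1S)-3-methyl-1-(2,4,6-trimethoxyphenyl)butyl]cyclopentan-1-one | CC(C)C[C@@H](c1c(OC)cc(OC)cc1OC)[C@@]1(C)CC/C(=C\C)C1=O
F6 | step 9 | (2R)-2-methyl-2-[(1S)-3-methyl-1-(2,4,6-trimethoxyphenyl)butyl]-5-[(2S)-4-(trimethylsilyl)but-3-yn-2-yl]cyclopentan-1-one, mixture at C5 | CC(C)C[C@@H](c1c(OC)cc(OC)cc1OC)[C@@]1(C)CCC(C1=O)[C@H](C)C#C[Si](C)(C)C
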